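The runs are calculated from invented constants.

Slowness late in a run is where I start, so here are the flasks and the earlier runs.

| flask | electrophile | nucleophile | gas | remark | time |
|---|---|---|---|---|---|
| Saturday's | 0.11 M | 0.208 M | 86 mM (held) | run made earlier |  |
| Thursday's | 0.080 M | 0.208 M | 86 mM (held) | run made earlier |  |
| green | 0.16 M | 0.210 M | 86 mM (held) |  | 20 min |
| grey | 0.16 M | 0.310 M | 86 mM (held) |  | 20 min |
| teal | 0.16 M | 0.470 M | 86 mM (held) |  | 20 min |

| run | time / min | electrophile / % | target / % |
|---|---|---|---|
| Saturday's | 1.50 | 73 | 23 |
| Saturday's | 3.00 | 56 | 39 |
| Saturday's | 5.00 | 43 | 46 |
| Saturday's | 6.00 | 32 | 47 |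
| Saturday's | 8.00 | 25 | 53 |
| Saturday's | 10.0 | 22 | 56 |
| Saturday's | 12.0 | 18 | 55 |
| Thursday's | 0.667 | 88 | 13 |
| Thursday's | 2.00 | 63 | 31 |
| Thursday's | 3.00 | 50 | 40 |
| Thursday's | 5.00 | 38 | 52 |
| Thursday's | 8.00 | 22 | 55 |
| Thursday's | 10.0 | 18 | 65 |
| Thursday's | 12.0 | 14 | 68 |

(scatter of a reading: 2 percentage points)

- percent here means electrophile units held: one side product counts as two
- at the start none of free base is dissolved
- the numbers in the tables scatter with a standard deviation of 2 percentage points
- on the list of suspects stand: electrophile + nucleophile -> acid set free + target; nucleophile + acid set free <-> protonated nucleophile; acid set free + free base <-> salt of the base; gas <-> free base; electrophile + target -> side product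

* part of the electrophile that has reacted at the end, green
* part of the electrophile that has reacted at the end, grey
* part of the electrophile that has reacted at the end, teal
* what raising the concentration of nucleophile from its lowest to its highest value here does to the part of the electrophile that has reacted (changes below 5 percentage points count as none) (it rises / no change / it falls)

Thursday's electrophile reads 50% at 3.00 min, which gives a first-step constant of about 1.11 /M/min. Saturday's electrophile decays between 8.00 min and 12.0 min at 0.0821 /min, slower than the 0.136 /min expected if nucleophile went one per electrophile, so I take the acid set free to bind a second nucleophile. Saturday's missing percent at 12.0 min, with each side product holding two units, set against the mid-run product of electrophile and target, gives a side-step constant of about 0.680 /M/min.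

My yardstick is the carrying share, the charged nucleophile over twice the charged electrophile: while it stands below one, it is the part of the electrophile the first step can turn before the nucleophile, then the limiting reagent, is used up. For green that is 65.6%, the bound from below. Each target can take one more electrophile into side product, so the bound from above is nucleophile over electrophile, 131%, which caps nothing short of the whole charge.

To tighten green I join the two ends. The first step runs for about 8.18 min, and then the ratio of electrophile to target falls by the side step, with target ahead by 0.0500 M. That gives 0.351 and 83.1% reacted.

Grey's share is 96.9%, nearly balanced, so by my reckoning the first step by itself reaches 87.7%, and the side step over the last 10.0 min lifts that to 95.6%. Teal's share is 147%, above one, so there the nucleophile is not the limiting reagent; its first step by itself gives 98.9% by my reckoning, and from green to teal my figures rise by about 16 percentage points.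

The forecast of 87%, 97% and 99.8%, with the trend "it rises", made on the ground that “the freed acid protonates it”, stands above my figures of 83.1%, 95.6% and 98.9% for green, grey and teal .

The flasks give 84.9% for green, 96.6% for grey and 99.8% for teal; with more nucleophile the part reacted goes as follows: it rises, by 15 points. Green keeps 8.0% of its nucleophile free at 20.0 min. Its first step has carried target plus half the side product, 61.5%, just under its carrying share of 65.6%.

    electrophile + nucleophile → acid set free + target (k = 1.16 /M/min)
    nucleophile + acid set free ⇌ protonated nucleophile, settled at all times (K = 5500 /M)
    acid set free + free base ⇌ salt of the base (K = 21000 /M, k = 3.22 /M/min)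
    gas ⇌ free base, rate k4*(csat - [free base]) (kL = 7.30 /min)
    electrophile + target → side product (k = 0.615 /M/min)

For a flask like grey with 0.12 M of nucleophile, the carrying share is 37.5% and the ceiling 75.0%, and joining the ends after 4.50 min gives a ratio of 2.54 and 58.8% reacted. That flask gives 59.7%, with side product holding most of its electrophile.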